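Both carbocycles are (+)-quinic (1R,3S,4R,5S) units, the mirror image of natural quinic acid, so each ring is built de novo. In each cyclohexane the carboxyl carbon on C1 and O5 are cis, so C5–C6–C1–C(=O)–O5 is a γ-butyrolactone, and C3–C4 carries the cis-diol. The route rests on disconnecting C3–C4: a SmI2 pinacol coupling of a dialdehyde whose two arms (CHO on C5, CH2CHO on C1) sit cis on an L-glutamate-derived lactone closes the cyclohexane, sets C3 and C4, and delivers the quinide bicycle in one operation. The tertiary oxygen is carried as a triethylsilyl ether, later the only protecting group the acyl unit needs.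

Key step: step 8

Remark: quinic acid numbering is used for every carbocycle (C1 bears the carboxyl carbon C7 and the tertiary oxygen, C3/C4 the cis-diol, C5 the oxygen cis to the carboxyl); "ent-quinic" means the (1R,3S,4R,5S) acid and "ent-quinide" its 1,5-lactone, and in the target both caffeoyl groups sit on O5.

Step 1
Reactants: 1 (S)-5-(hydroxymethyl)dihydrofuran-2(3H)-one
Product: 2 (S)-5-(trityloxymethyl)dihydrofuran-2(3H)-one
Conditions: TrCl, Et3N, DMAP (cat.), DCM, rt
Reagents that add atoms: trityl chloride, ClC(c1ccccc1)(c1ccccc1)c1ccccc1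
Why: Tritylation of the primary alcohol (DMAP-assisted etherification via the trityl cation) is routine for this lactone, touches no stereocentre and installs the bulky group that shields one ring face in steps 2 and 3.

Step 2
Reactants: 2 (S)-5-(trityloxymethyl)dihydrofuran-2(3H)-one; 3 allyl bromide
Product: 5 (3R,5S)-3-allyl-5-(trityloxymethyl)dihydrofuran-2(3H)-one, via lithium enolate 4 (not isolated)
Conditions: LiN(i-Pr)2, THF, −78 °C; then allyl bromide, −78 to −40 °C
Reagents that add atoms: allyl bromide 3, C=CCBr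
Why: Enolate alkylation of the lactone should place the allyl group anti to the C5 trityloxymethyl substituent (trans product), although this C3 configuration is erased again in step 3.

Step 3
Reactants: 5 (3R,5S)-3-allyl-5-(trityloxymethyl)dihydrofuran-2(3H)-one
Product: 7 (3R,5S)-3-allyl-3-hydroxy-5-(trityloxymethyl)dihydrofuran-2(3H)-one, via potassium enolate 6 (not isolated)
Conditions: KN(SiMe3)2, THF, −78 °C; then 2-(phenylsulfonyl)-3-phenyloxaziridine, −78 °C; AcOH
Reagents that add atoms: 2-(phenylsulfonyl)-3-phenyloxaziridine, O=S(=O)(c1ccccc1)N1OC1c1ccccc1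
Why: In this Davis oxidation the oxaziridine oxygen should add to the planar tetrasubstituted enolate on the face anti to the C5 trityloxymethyl group, so the hydroxyl ends trans and the allyl group cis to that substituent, which sets the future C1.

Step 4
Reactants: 7 (3R,5S)-3-allyl-3-hydroxy-5-(trityloxymethyl)dihydrofuran-2(3H)-one
Product: 8 (3R,5S)-3-allyl-3-(triethylsilyloxy)-5-(trityloxymethyl)dihydrofuran-2(3H)-one
Conditions: TESOTf, 2,6-lutidine, DCM, −78 to 0 °C
Reagents that add atoms: triethylsilyl trifluoromethanesulfonate, CC[Si](CC)(CC)OS(=O)(=O)C(F)(F)F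
Why: Silylation of a hindered tertiary alcohol with a silyl triflate and a hindered pyridine base is standard, avoids alkoxide chemistry at the lactone and changes no stereocentre.

Step 5
Reactants: 8 (3R,5S)-3-allyl-3-(triethylsilyloxy)-5-(trityloxymethyl)dihydrofuran-2(3H)-one
Product: 9 (3R,5S)-3-allyl-5-(hydroxymethyl)-3-(triethylsilyloxy)dihydrofuran-2(3H)-one
Conditions: CSA (cat.), MeOH/DCM, 0 °C
Reagents that add atoms: none
Why: Acid-catalysed solvolysis of the trityl ether (ionisation to the trityl cation, trapped by methanol) should be much faster than cleavage of the hindered tertiary silyl ether, whose oxygen is deactivated by the adjacent carbonyl.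

Step 6
Reactants: 9 (3R,5S)-3-allyl-5-(hydroxymethyl)-3-(triethylsilyloxy)dihydrofuran-2(3H)-one
Product: 10 (2S,4R)-4-allyl-5-oxo-4-(triethylsilyloxy)oxolane-2-carbaldehyde
Conditions: TEMPO (cat.), PhI(OAc)2, DCM, rt
Reagents that add atoms: none
Why: The oxoammonium (TEMPO/PhI(OAc)2) oxidation stops at the aldehyde under base-free, anhydrous conditions, which should protect the epimerisable centre next to the lactone oxygen and leave the alkene untouched.

Step 7
Reactants: 10 (2S,4R)-4-allyl-5-oxo-4-(triethylsilyloxy)oxolane-2-carbaldehyde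
Product: 12 (3S,5S)-5-formyl-2-oxo-3-(triethylsilyloxy)oxolane-3-acetaldehyde, via ozonide 11 (not isolated)
Conditions: O3, DCM, −78 °C; then PPh3, −78 °C to rt; Ph3PO precipitated from cold Et2O/pentane, crude product used at once
Reagents that add atoms: ozone, [O-][O+]=O
Why: Ozonolysis (Criegee mechanism) with phosphine reduction of the ozonide converts the terminal alkene into the second aldehyde without base or water, so the C5 centre should not epimerise and the dialdehyde need not be stored.

Step 8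
Reactants: 12 (3S,5S)-5-formyl-2-oxo-3-(triethylsilyloxy)oxolane-3-acetaldehyde
Product: 13 (1R,3S,4S,5S)-3,4-dihydroxy-1-(triethylsilyloxy)-6-oxabicyclo[3.2.1]octan-7-one (1-O-triethylsilyl-ent-quinide)
Conditions: SmI2 (3 equiv), t-BuOH (3 equiv), THF, −78 °C to rt; 12 added slowly to the SmI2 solution
Reagents that add atoms: none
Why: Divalent samarium transfers one electron to an aldehyde (most readily the C5-bound one) to give a samarium ketyl, whose carbon adds to the second, samarium-coordinated aldehyde, and a second electron transfer leaves the cis-diolate of trivalent samarium, which t-BuOH protonates. This is the known SmI2 pinacol cyclisation of 1,6-dialdehydes to cis-cyclohexane-1,2-diols, as used for inositols and carbasugars. The cyclohexane C1–C6 closes in a 6-exo-trig mode by forming C3–C4, and because both arms are cis on the rigid γ-lactone the 6-oxabicyclo[3.2.1]octan-7-one skeleton appears directly. The cis relationship of O3 and O4 comes from both oxygens being bound to one samarium in the cyclic transition state. The face is fixed by the bicycle: an O3 pointing towards the lactone bridge would be axial and clash with C7 and O5, so O3 should be equatorial and its cis partner O4 axial, anti to the C5–O5 bond, which dipole minimisation next to an α-oxygen also favours. The step needs this cis, anti-to-O5 diol rather than the trans-diequatorial 4-epimer or reductive loss of the C5–O5 bond, and low temperature, absence of HMPA and slow addition to excess SmI2 should favour ring closure over further reduction of the ketyl.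

Step 9
Reactants: 13 1-O-triethylsilyl-ent-quinide
Product: 14 3,4-O-isopropylidene-1-O-triethylsilyl-ent-quinide
Conditions: 2,2-dimethoxypropane, PPTS (cat.), acetone, rt
Reagents that add atoms: 2,2-dimethoxypropane, COC(C)(C)OC
Why: Acid-catalysed transketalisation closes a dioxolane across the cis C3/C4 diol, the only diol present, under mild catalysis that should spare the tertiary silyl ether.

Step 10
Reactants: 14 3,4-O-isopropylidene-1-O-triethylsilyl-ent-quinide
Product: 15 allyl 3,4-O-isopropylidene-1-O-triethylsilyl-ent-quinate (free 5-OH)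
Conditions: NaH (cat.), allyl alcohol, 0 °C to rt; AcOH quench before evaporation
Reagents that add atoms: allyl alcohol, C=CCO
Why: Alkoxide-catalysed alcoholysis (transesterification) relieves the strain of the bridged lactone and, in neat allyl alcohol, should be driven to the open allyl ester, freeing O5 with its C–O bond untouched.

Step 11
Reactants: 16 caffeic acid
Product: 18 (E)-3-[3,4-bis(methoxymethoxy)phenyl]prop-2-enoic acid, via methoxymethyl ester 17 (not isolated)
Conditions: MOMCl (3.3 equiv), i-Pr2NEt, DCM, 0 °C to rt; concentrate; LiOH, THF/MeOH/H2O, rt; 1 M HCl to pH 4 at 0 °C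
Reagents that add atoms: chloromethyl methyl ether, COCCl
Why: O-Alkylation with MOMCl caps both phenols and, transiently, the acid, and saponification then cleaves only the methoxymethyl ester because aryl MOM ethers are base-stable.

Step 12
Reactants: 15 allyl 3,4-O-isopropylidene-1-O-triethylsilyl-ent-quinate; 18 (E)-3-[3,4-bis(methoxymethoxy)phenyl]prop-2-enoic acid
Product: 19 allyl 5-O-[(E)-3,4-bis(methoxymethoxy)cinnamoyl]-3,4-O-isopropylidene-1-O-triethylsilyl-ent-quinate
Conditions: DCC, DMAP, DCM, 0 °C to rt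
Reagents that add atoms: none
Why: Steglich esterification acylates the only free hydroxyl, the secondary O5, with retention at C5 since its C–O bond is not broken.

Step 13
Reactants: 19 allyl 5-O-[(E)-3,4-bis(methoxymethoxy)cinnamoyl]-3,4-O-isopropylidene-1-O-triethylsilyl-ent-quinate
Product: 20 5-O-[(E)-3,4-bis(methoxymethoxy)cinnamoyl]-3,4-O-isopropylidene-1-O-triethylsilyl-ent-quinic acid (unit A)
Conditions: Pd(PPh3)4 (cat.), morpholine, THF, rt; cold citric acid wash
Reagents that add atoms: none
Why: In this Tsuji–Trost deallylation zerovalent palladium ionises the allyl ester and morpholine traps the π-allyl complex, neutral conditions that should leave the silyl ether, the acetals and the cinnamate intact.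

Step 14
Reactants: 19 allyl 5-O-[(E)-3,4-bis(methoxymethoxy)cinnamoyl]-3,4-O-isopropylidene-1-O-triethylsilyl-ent-quinate
Product: 21 allyl 5-O-[(E)-3,4-bis(methoxymethoxy)cinnamoyl]-3,4-O-isopropylidene-ent-quinate (free tertiary 1-OH; unit B)
Conditions: HF·pyridine, pyridine, THF, 0 °C to rt
Reagents that add atoms: none
Why: Fluoride-mediated desilylation with buffered HF·pyridine removes the triethylsilyl ether without base, so no acyl migration or ester cleavage is expected and the acetonide and MOM ethers should survive.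

Step 15
Reactants: 20 unit A acid; 21 unit B tertiary alcohol
Product: 23 allyl 1-O-{5-O-[(E)-3,4-bis(methoxymethoxy)cinnamoyl]-3,4-O-isopropylidene-1-O-triethylsilyl-ent-quinoyl}-5-O-[(E)-3,4-bis(methoxymethoxy)cinnamoyl]-3,4-O-isopropylidene-ent-quinate, via acid chloride 22 (not isolated)
Conditions: 1-chloro-N,N,2-trimethylprop-1-en-1-amine, DCM, 0 °C to rt; then 21, Et3N, DMAP (1 equiv), DCM, rt to 40 °C
Reagents that add atoms: none
Why: This is a DMAP-catalysed acylation of a tertiary alcohol by an acid chloride made under neutral conditions; the chloride has no α-hydrogen (no ketene pathway) and the alcohol has no other nucleophilic site, so the hindered ester can be forced by time and temperature.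

Step 16
Reactants: 23 protected allyl ester dimer
Product: 24 1-O-{5-O-[(E)-3,4-bis(methoxymethoxy)cinnamoyl]-3,4-O-isopropylidene-1-O-triethylsilyl-ent-quinoyl}-5-O-[(E)-3,4-bis(methoxymethoxy)cinnamoyl]-3,4-O-isopropylidene-ent-quinic acid
Conditions: Pd(PPh3)4 (cat.), morpholine, THF, rt; cold citric acid wash
Reagents that add atoms: none
Why: Tsuji–Trost deallylation as in step 13 frees the carboxyl of unit B under neutral conditions to which the three remaining esters should not respond.

Step 17
Reactants: 24 protected dimer acid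
Product: 25 1-O-(5-O-caffeoyl-ent-quinoyl)-5-O-caffeoyl-ent-quinic acid (CNP0107948.2)
Conditions: TFA/H2O (9:1), 0 °C to rt; evaporation, reversed-phase purification
Reagents that add atoms: none
Why: Acid-catalysed hydrolysis should remove both acetonides, the four aryl MOM acetals and the silyl ether in one operation at low pH, where caffeoyl migration is slow, as is usual for acetonide-protected caffeoylquinic acids.

Compound list
1 | (S)-5-(hydroxymethyl)dihydrofuran-2(3H)-one | OC[C@@H]1CCC(=O)O1 | starting material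
2 | (S)-5-(trityloxymethyl)dihydrofuran-2(3H)-one | O(C[C@@H]1CCC(=O)O1)C(c2ccccc2)(c2ccccc2)c2ccccc2 | intermediate
3 | allyl bromide | C=CCBr | starting material
4 | lithium enolate of 2 | O(C[C@@H]1CC=C([O-])O1)C(c2ccccc2)(c2ccccc2)c2ccccc2.[Li+] | intermediate
5 | (3R,5S)-3-allyl-5-(trityloxymethyl)dihydrofuran-2(3H)-one (allyl trans to CH2OTr) | O(C[C@@H]1C[C@@H](CC=C)C(=O)O1)C(c2ccccc2)(c2ccccc2)c2ccccc2 | intermediate
6 | potassium enolate of 5 | O(C[C@@H]1CC(CC=C)=C([O-])O1)C(c2ccccc2)(c2ccccc2)c2ccccc2.[K+] | intermediate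
7 | (3R,5S)-3-allyl-3-hydroxy-5-(trityloxymethyl)dihydrofuran-2(3H)-one (OH trans, allyl cis to CH2OTr) | O(C[C@@H]1C[C@](O)(CC=C)C(=O)O1)C(c2ccccc2)(c2ccccc2)c2ccccc2 | intermediate
8 | (3R,5S)-3-allyl-3-(triethylsilyloxy)-5-(trityloxymethyl)dihydrofuran-2(3H)-one | O(C[C@@H]1C[C@](O[Si](CC)(CC)CC)(CC=C)C(=O)O1)C(c2ccccc2)(c2ccccc2)c2ccccc2 | intermediate
9 | (3R,5S)-3-allyl-5-(hydroxymethyl)-3-(triethylsilyloxy)dihydrofuran-2(3H)-one | OC[C@@H]1C[C@](O[Si](CC)(CC)CC)(CC=C)C(=O)O1 | intermediate
10 | (2S,4R)-4-allyl-5-oxo-4-(triethylsilyloxy)oxolane-2-carbaldehyde | O=C[C@@H]1C[C@](O[Si](CC)(CC)CC)(CC=C)C(=O)O1 | intermediate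
11 | ozonide (1,2,4-trioxolane) of 10, mixture at the trioxolane carbon | O=C[C@@H]1C[C@](O[Si](CC)(CC)CC)(CC2OCOO2)C(=O)O1 | intermediate
12 | (3S,5S)-5-formyl-2-oxo-3-(triethylsilyloxy)oxolane-3-acetaldehyde (both aldehyde arms cis) | O=C[C@@H]1C[C@](O[Si](CC)(CC)CC)(CC=O)C(=O)O1 | intermediate
13 | (1R,3S,4S,5S)-3,4-dihydroxy-1-(triethylsilyloxy)-6-oxabicyclo[3.2.1]octan-7-one (1-O-triethylsilyl-ent-quinide) | O=C1O[C@H]2C[C@]1(O[Si](CC)(CC)CC)C[C@H](O)[C@@H]2O | intermediate
14 | 3,4-O-isopropylidene-1-O-triethylsilyl-ent-quinide | O=C1O[C@H]2C[C@]1(O[Si](CC)(CC)CC)C[C@H](OC3(C)C)[C@@H]2O3 | intermediate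
15 | allyl 3,4-O-isopropylidene-1-O-triethylsilyl-ent-quinate (free 5-OH) | O[C@H]1C[C@](C(=O)OCC=C)(O[Si](CC)(CC)CC)C[C@H](OC2(C)C)[C@@H]1O2 | intermediate
16 | caffeic acid, (E)-3-(3,4-dihydroxyphenyl)prop-2-enoic acid | O=C(O)/C=C/c1ccc(O)c(O)c1 | starting material
17 | methoxymethyl (E)-3-[3,4-bis(methoxymethoxy)phenyl]prop-2-enoate | COCOC(=O)/C=C/c1ccc(OCOC)c(OCOC)c1 | intermediate
18 | (E)-3-[3,4-bis(methoxymethoxy)phenyl]prop-2-enoic acid | O=C(O)/C=C/c1ccc(OCOC)c(OCOC)c1 | intermediate
19 | allyl 5-O-[(E)-3,4-bis(methoxymethoxy)cinnamoyl]-3,4-O-isopropylidene-1-O-triethylsilyl-ent-quinate | O=C(/C=C/c3ccc(OCOC)c(OCOC)c3)O[C@H]1C[C@](C(=O)OCC=C)(O[Si](CC)(CC)CC)C[C@H](OC2(C)C)[C@@H]1O2 | intermediate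
20 | 5-O-[(E)-3,4-bis(methoxymethoxy)cinnamoyl]-3,4-O-isopropylidene-1-O-triethylsilyl-ent-quinic acid | O=C(/C=C/c3ccc(OCOC)c(OCOC)c3)O[C@H]1C[C@](C(=O)O)(O[Si](CC)(CC)CC)C[C@H](OC2(C)C)[C@@H]1O2 | intermediate
21 | allyl 5-O-[(E)-3,4-bis(methoxymethoxy)cinnamoyl]-3,4-O-isopropylidene-ent-quinate (free 1-OH) | O=C(/C=C/c3ccc(OCOC)c(OCOC)c3)O[C@H]1C[C@](C(=O)OCC=C)(O)C[C@H](OC2(C)C)[C@@H]1O2 | intermediate
22 | acid chloride of 20 | O=C(/C=C/c3ccc(OCOC)c(OCOC)c3)O[C@H]1C[C@](C(=O)Cl)(O[Si](CC)(CC)CC)C[C@H](OC2(C)C)[C@@H]1O2 | intermediate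
23 | allyl 1-O-{5-O-[(E)-3,4-bis(methoxymethoxy)cinnamoyl]-3,4-O-isopropylidene-1-O-triethylsilyl-ent-quinoyl}-5-O-[(E)-3,4-bis(methoxymethoxy)cinnamoyl]-3,4-O-isopropylidene-ent-quinate | O=C(/C=C/c3ccc(OCOC)c(OCOC)c3)O[C@H]1C[C@](C(=O)O[C@@]4(C(=O)OCC=C)C[C@H](OC(=O)/C=C/c5ccc(OCOC)c(OCOC)c5)[C@@H](OC6(C)C)[C@@H](O6)C4)(O[Si](CC)(CC)CC)C[C@H](OC2(C)C)[C@@H]1O2 | intermediate
24 | free acid corresponding to 23 (carboxyl of unit B unmasked) | O=C(/C=C/c3ccc(OCOC)c(OCOC)c3)O[C@H]1C[C@](C(=O)O[C@@]4(C(=O)O)C[C@H](OC(=O)/C=C/c5ccc(OCOC)c(OCOC)c5)[C@@H](OC6(C)C)[C@@H](O6)C4)(O[Si](CC)(CC)CC)C[C@H](OC2(C)C)[C@@H]1O2 | intermediate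
25 | 1-O-(5-O-caffeoyl-ent-quinoyl)-5-O-caffeoyl-ent-quinic acid (CNP0107948.2) | O=C(/C=C/c1ccc(O)c(O)c1)O[C@H]1C[C@@](O)(C(=O)O[C@@]2(C(=O)O)C[C@H](OC(=O)/C=C/c3ccc(O)c(O)c3)[C@@H](O)[C@@H](O)C2)C[C@H](O)[C@@H]1O | target

Total step count: 17. Longest linear sequence: 15 steps (steps 1–10, 12, 13 or 14, 15, 16, 17).

Steps most likely to fail

Step 8. The ketyl at the α-acyloxy aldehyde may take up a second electron and expel the lactone carboxylate from C5 (ring opening), or the diol may close trans, with O4 syn to O5. The fallback leaves from aldehyde 10 and gives up the reductive closure. Wittig methylenation (Ph3P=CH2 from Ph3PCH3Br and KN(SiMe3)2, THF, −78 °C) would give (3R,5S)-3-allyl-3-(triethylsilyloxy)-5-vinyldihydrofuran-2(3H)-one F1. Ring-closing metathesis with second-generation Grubbs catalyst (dilute DCM, 40 °C) would join the cis vinyl and allyl arms to (1R,5S)-1-(triethylsilyloxy)-6-oxabicyclo[3.2.1]oct-3-en-7-one F2. OsO4 (cat.)/NMO would then add the cis-diol from the face away from the lactone bridge, the established outcome on this bicyclic alkene type, and the route is rejoined at 13.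

Step 15. Acyl transfer from the quaternary acid chloride to the axial, hindered tertiary hydroxyl of the open-chain ester may be too slow, so the activated acid is lost to hydrolysis or decomposition. The fallback leaves from 14 and acylates the lactone form, whose equatorial tertiary hydroxyl is the more accessible one. HF·pyridine would give 3,4-O-isopropylidene-ent-quinide F3. Acid chloride 22 with Et3N/DMAP would give 1-O-{5-O-[(E)-3,4-bis(methoxymethoxy)cinnamoyl]-3,4-O-isopropylidene-1-O-triethylsilyl-ent-quinoyl}-3,4-O-isopropylidene-ent-quinide F4. One equivalent of LiOH (THF/H2O, 0 °C), relying on the strain and α-acyloxy activation of the lactone, would give the lithium carboxylate of the ring-opened hydroxy acid F5. Allyl bromide 3 in DMF would turn this into allyl 1-O-{5-O-[(E)-3,4-bis(methoxymethoxy)cinnamoyl]-3,4-O-isopropylidene-1-O-triethylsilyl-ent-quinoyl}-3,4-O-isopropylidene-ent-quinate F6, with free 5-OH. DCC/DMAP esterification of F6 with acid 18 rejoins the route at 23.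

Step 5. The tertiary triethylsilyl ether may be lost together with the trityl ether under the acid. The fallback leaves from 7 and removes the trityl group before any silyl ether exists. CSA/MeOH would give (3R,5S)-3-allyl-3-hydroxy-5-(hydroxymethyl)dihydrofuran-2(3H)-one F7. TESOTf/2,6-lutidine would silylate both hydroxyls to (3R,5S)-3-allyl-3-(triethylsilyloxy)-5-[(triethylsilyloxy)methyl]dihydrofuran-2(3H)-one F8. Swern conditions ((COCl)2, DMSO, DCM, −78 to −30 °C, then i-Pr2NEt) are known to cleave and oxidise primary triethylsilyl ethers directly while leaving hindered ones, which would rejoin the route at aldehyde 10.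

Further compounds
F1 | step 8 | (3R,5S)-3-allyl-3-(triethylsilyloxy)-5-vinyldihydrofuran-2(3H)-one | C=C[C@@H]1C[C@](O[Si](CC)(CC)CC)(CC=C)C(=O)O1
F2 | step 8 | (1R,5S)-1-(triethylsilyloxy)-6-oxabicyclo[3.2.1]oct-3-en-7-one | O=C1O[C@H]2C[C@]1(O[Si](CC)(CC)CC)CC=C2
F3 | step 15 | 3,4-O-isopropylidene-ent-quinide | O=C1O[C@H]2C[C@]1(O)C[C@H](OC3(C)C)[C@@H]2O3
F4 | step 15 | 1-O-{5-O-[(E)-3,4-bis(methoxymethoxy)cinnamoyl]-3,4-O-isopropylidene-1-O-triethylsilyl-ent-quinoyl}-3,4-O-isopropylidene-ent-quinide | O=C(/C=C/c3ccc(OCOC)c(OCOC)c3)O[C@H]1C[C@](C(=O)O[C@]4(C(=O)O[C@H]5C4)C[C@H](OC6(C)C)[C@@H]5O6)(O[Si](CC)(CC)CC)C[C@H](OC2(C)C)[C@@H]1O2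
F5 | step 15 | lithium 1-O-{5-O-[(E)-3,4-bis(methoxymethoxy)cinnamoyl]-3,4-O-isopropylidene-1-O-triethylsilyl-ent-quinoyl}-3,4-O-isopropylidene-ent-quinate | O=C(/C=C/c3ccc(OCOC)c(OCOC)c3)O[C@H]1C[C@](C(=O)O[C@@]4(C(=O)[O-])C[C@H](O)[C@@H](OC6(C)C)[C@@H](O6)C4)(O[Si](CC)(CC)CC)C[C@H](OC2(C)C)[C@@H]1O2.[Li+]
F6 | step 15 | allyl 1-O-{5-O-[(E)-3,4-bis(methoxymethoxy)cinnamoyl]-3,4-O-isopropylidene-1-O-triethylsilyl-ent-quinoyl}-3,4-O-isopropylidene-ent-quinate | O=C(/C=C/c3ccc(OCOC)c(OCOC)c3)O[C@H]1C[C@](C(=O)O[C@@]4(C(=O)OCC=C)C[C@H](O)[C@@H](OC6(C)C)[C@@H](O6)C4)(O[Si](CC)(CC)CC)C[C@H](OC2(C)C)[C@@H]1O2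
F7 | step 5 | (3R,5S)-3-allyl-3-hydroxy-5-(hydroxymethyl)dihydrofuran-2(3H)-one | OC[C@@H]1C[C@](O)(CC=C)C(=O)O1
F8 | step 5 | (3R,5S)-3-allyl-3-(triethylsilyloxy)-5-[(triethylsilyloxy)methyl]dihydrofuran-2(3H)-one | CC[Si](CC)(CC)OC[C@@H]1C[C@](O[Si](CC)(CC)CC)(CC=C)C(=O)O1
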